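**Assumptions (one line each)**
- The target is the C2-symmetric isomer. Both benzylic centres are (R) by CIP for the drawn enol tautomer (priorities: trione C2 > aryl > iPr > H), and this holds for the benzyl-protected precursor too.
- The sense of induction in Step 7 cannot be predicted for this new substrate class. One pilot run decides which ligand enantiomer gives the (R,R) product.
- Building-block reagents that supply carbon (MeI, DMF, hexanoyl chloride, BnBr, iPr2Zn) are numbered as reactants and repeated under "Reagents that add atoms".

## Retrosynthetic overview

1. Target 15 ⇐ tri-O-benzyl ether 14 by neutral global hydrogenolysis.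
2. Key step: both C(sp3)–iPr bonds of 14 are cut at once, giving the achiral bis(arylidene-syncarpic acid) 12 and iPr2Zn (two-directional catalytic asymmetric conjugate addition). This replaces the usual Friedel–Crafts/Michael union of an acylphloroglucinol with isobutylidene-syncarpic acid.
3. 12 ⇐ double Knoevenagel condensation of dialdehyde 11 with two equivalents of syncarpic acid 4.
4. 11 ⇐ phloroglucinol (diformylation, hexanoylation, tri-O-benzylation); 4 ⇐ 2,4,6-trihydroxyacetophenone (dearomatising tetramethylation, deacetylation).
5. Ring order: no ring is built de novo. The two trione rings are made first by dearomatising a phloroglucinol ring; the central arene is phloroglucinol itself.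

## Route

**Step 1**
Reactants: 1, 2,4,6-trihydroxyacetophenone; 2, iodomethane
Product: 3, 2-acetyl-4,4,6,6-tetramethylcyclohexane-1,3,5-trione (enol form, "acetylsyncarpic acid")
Conditions: NaOMe (6 equiv), MeI (8 equiv), MeOH, 0 °C → reflux; aq HCl work-up
Reagents that add atoms: iodomethane, CI (four CH3 groups)
Why: Exhaustive dearomatising C-methylation of the phloroglucinol polyanion; in protic solvent the soft electrophile alkylates the two free ring carbons twice each, and the acetyl-bearing carbon stays as the enolised β-triketone.

**Step 2**
Reactants: 3
Product: 4, syncarpic acid (2,2,4,4-tetramethylcyclohexane-1,3,5-trione)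
Conditions: 6 M aq HCl, reflux
Reagents that add atoms: none (acetyl leaves as AcOH; water supplies only H)
Why: Acid-mediated retro-Claisen deacylation of the exocyclic acyl group of a β-triketone; the ring ketones are flanked by quaternary carbons and cannot cleave the same way.

**Step 3**
Reactants: 5, phloroglucinol; 6, N,N-dimethylformamide
Product: 7, 2,4,6-trihydroxybenzene-1,3-dicarbaldehyde
Conditions: POCl3 (2.5 equiv), DMF (2.5 equiv), EtOAc, 0 °C → rt; then H2O, 50 °C
Reagents that add atoms: DMF, CN(C)C=O (formyl carbon, twice); water, O (aldehyde oxygen on iminium hydrolysis)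
Why: Double Vilsmeier–Haack formylation of the highly nucleophilic arene; it stops cleanly at the dialdehyde because the bis(iminium)/keto-enamine intermediate is too deactivated for a third attack.

**Step 4**
Reactants: 7; 8, hexanoyl chloride
Product: 9, 5-hexanoyl-2,4,6-trihydroxybenzene-1,3-dicarbaldehyde
Conditions: hexanoyl chloride (1.5 equiv), AlCl3 (4 equiv), PhNO2, 80 °C; ice/2 M HCl
Reagents that add atoms: hexanoyl chloride, CCCCCC(=O)Cl
Why: Friedel–Crafts acylation at the only free ring position (the same reactivity that gives triacylphloroglucinols); any O-hexanoate formed converges on the C-acyl product by Fries rearrangement under the same conditions.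

**Step 5**
Reactants: 9; 10, benzyl bromide
Product: 11, 2,4,6-tris(benzyloxy)-5-hexanoylbenzene-1,3-dicarbaldehyde
Conditions: BnBr (4.5 equiv), K2CO3 (5 equiv), TBAI (cat.), DMF, 60 °C
Reagents that add atoms: benzyl bromide, BrCc1ccccc1 (three benzyl groups)
Why: Williamson etherification; the phenoxides are vinylogous carboxylates on a fully substituted ring, so O-alkylation is the only productive path, and the non-enolisable aldehydes and weakly acidic ketone tolerate carbonate base.

**Step 6**
Reactants: 11; 4, syncarpic acid (2.2 equiv)
Product: 12, 2,2'-{[2,4,6-tris(benzyloxy)-5-hexanoyl-1,3-phenylene]dimethanylylidene}bis(4,4,6,6-tetramethylcyclohexane-1,3,5-trione); achiral, no E/Z isomers because each trione is symmetric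
Conditions: piperidine/AcOH (20 mol % each), 4 Å MS, toluene, 40 °C; no Lewis acid; store cold
Reagents that add atoms: none other than reactant 4
Why: Two-fold Knoevenagel condensation via iminium activation of the aldehydes by the acidic cyclic 1,3-diketone; the product cannot enolise, the hindered aryl ketone does not condense, and a second Michael addition of 4 (the usual 2:1 adduct) is sterically blocked by the two ortho benzyloxy groups.

**Step 7 (key step)**
Reactants: 12; 13, diisopropylzinc
Product: 14, 1-{2,4,6-tris(benzyloxy)-3,5-bis[(1R)-1-(2-hydroxy-3,3,5,5-tetramethyl-4,6-dioxocyclohex-1-en-1-yl)-2-methylpropyl]phenyl}hexan-1-one, the (R,R) isomer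
Conditions: iPr2Zn (5 equiv, 1 M in toluene), Cu(OTf)2 (10 mol %), BINOL-derived N,N-bis(1-phenylethyl)phosphoramidite (20 mol %; the diastereomer with its axis unlike both amine centres, of the enantiomeric series that gives (R,R)-14), toluene/DME, −40 → −20 °C, rigorously O2-free; 1 M HCl work-up; chromatography to remove the meso isomer
Reagents that add atoms: diisopropylzinc, CC(C)[Zn]C(C)C (two isopropyl groups)
Why: Proposed new method: an L*Cu–iPr species (from Cu/Zn transmetalation) π-complexes the exocyclic C=C of the Zn-chelated alkylidene-1,3-dione, and oxidative addition/reductive elimination delivers iPr to one enantiotopic face of each benzylic carbon under ligand control, giving a stabilised zinc trione enolate that is protonated to the enol on work-up; the closest known reaction is the Cu/phosphoramidite-catalysed enantioselective conjugate addition of dialkylzincs (including iPr2Zn) to arylidene Meldrum's acids and enones, and because the two centres are set independently by the same catalyst, the minor-face events are diverted into the separable meso isomer, raising the ee of the (R,R) product (Horeau amplification).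

**Step 8**
Reactants: 14
Product: 15, myrtucommulone F, 1-{2,4,6-trihydroxy-3,5-bis[(1R)-1-(2-hydroxy-3,3,5,5-tetramethyl-4,6-dioxocyclohex-1-en-1-yl)-2-methylpropyl]phenyl}hexan-1-one
Conditions: H2 (1 atm), 10% Pd/C, EtOAc, rt; stop at full conversion
Reagents that add atoms: none
Why: Catalytic hydrogenolysis of the three aryl benzyl ethers under neutral conditions, which avoids both the acid-catalysed cyclodehydration to xanthene-type ethers and the base-promoted retro-Michael that would scramble the benzylic centres; the chelated aryl ketone and the enolised triones are not reduced at 1 atm.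

## Compound list

1 | 2,4,6-trihydroxyacetophenone | CC(=O)c1c(O)cc(O)cc1O | starting material
2 | iodomethane | CI | starting material
3 | 2-acetyl-4,4,6,6-tetramethylcyclohexane-1,3,5-trione (enol) | CC(=O)C1=C(O)C(C)(C)C(=O)C(C)(C)C1=O | intermediate
4 | syncarpic acid | CC1(C)C(=O)CC(=O)C(C)(C)C1=O | intermediate
5 | phloroglucinol | Oc1cc(O)cc(O)c1 | starting material
6 | N,N-dimethylformamide | CN(C)C=O | starting material
7 | 2,4,6-trihydroxybenzene-1,3-dicarbaldehyde | O=Cc1c(O)cc(O)c(C=O)c1O | intermediate
8 | hexanoyl chloride | CCCCCC(=O)Cl | starting material
9 | 5-hexanoyl-2,4,6-trihydroxybenzene-1,3-dicarbaldehyde | CCCCCC(=O)c1c(O)c(C=O)c(O)c(C=O)c1O | intermediate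
10 | benzyl bromide | BrCc1ccccc1 | starting material
11 | 2,4,6-tris(benzyloxy)-5-hexanoylbenzene-1,3-dicarbaldehyde | CCCCCC(=O)c1c(OCc2ccccc2)c(C=O)c(OCc2ccccc2)c(C=O)c1OCc1ccccc1 | intermediate
12 | bis(arylidene-syncarpic acid) | CCCCCC(=O)c1c(OCc2ccccc2)c(C=C2C(=O)C(C)(C)C(=O)C(C)(C)C2=O)c(OCc2ccccc2)c(C=C2C(=O)C(C)(C)C(=O)C(C)(C)C2=O)c1OCc1ccccc1 | intermediate
13 | diisopropylzinc | CC(C)[Zn]C(C)C | starting material
14 | (R,R)-tri-O-benzyl myrtucommulone F | CCCCCC(=O)c1c(OCc2ccccc2)c([C@H](C2=C(O)C(C)(C)C(=O)C(C)(C)C2=O)C(C)C)c(OCc2ccccc2)c([C@H](C2=C(O)C(C)(C)C(=O)C(C)(C)C2=O)C(C)C)c1OCc1ccccc1 | intermediate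
15 | myrtucommulone F | CCCCCC(=O)c1c(O)c([C@H](C2=C(O)C(C)(C)C(=O)C(C)(C)C2=O)C(C)C)c(O)c([C@H](C2=C(O)C(C)(C)C(=O)C(C)(C)C2=O)C(C)C)c1O | target

## Summary

Total steps: 8 (convergent). Longest linear sequence: 6 (phloroglucinol → 7 → 9 → 11 → 12 → 14 → 15; the syncarpic acid branch is 2 steps and joins at Step 6).

**Three steps most likely to fail, each with a fallback that changes the approach**

1. **Step 7, double asymmetric iPr addition.** Risks: the β-carbon is flanked by two ortho benzyloxy groups; iPr2Zn can add by an uncatalysed radical pathway and erode ee; the facial sense is unknown. Fallback: switch nucleophile class and metal. Use Rh(I)/chiral diene-catalysed asymmetric 1,4-addition of potassium isopropenyltrifluoroborate (a flatter sp2 nucleophile) to 12, then let the final H2/Pd-C step both saturate the isopropenyl groups and remove the benzyl ethers.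

2. **Step 5, exhaustive O-benzylation.** Risk: three doubly chelated phenols on a hexasubstituted ring may alkylate incompletely or at carbon. Fallback: protect first, functionalise later. Start from 1,3,5-tris(benzyloxy)benzene, tribrominate with NBS, then run sequential Br/metal exchange with trapping by DMF (twice) and hexanal (followed by oxidation) to reach 11 without ever alkylating a chelated phenol.

3. **Step 6, bis-Knoevenagel.** Risks: hindered aldehydes; possible 2:1 Michael adducts; possible [1,5]-hydride shift/cyclisation of the benzyl ethers onto the very electrophilic alkylidene. Fallback: reverse the order of bond formation. Add an isopropyl-metal to the aldehydes of 11 to give the bis(benzylic carbinol), then form the C–C(trione) bonds by chiral phosphoric acid (chiral counter-anion) controlled SN1 alkylation of syncarpic acid 4 with the trialkoxy-stabilised benzylic cations, which gives 14 directly.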